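**Plan**
- Retrosynthesis: the 4'-O–CH3 bond of the aryl ring is cut first, then O1–C2 (dihydrofuran ring), then C6–C7 and C3a=C4 of the cyclohexadienone ring, then C3–CH3 and C3–C3a, and last C5–allyl.
- Forward: enone 4 (aryl ring, C2, C3, C3a, C7a, C7) and aldehyde ester 11 (C4, C5, C6 with allyl and OMe) are joined by conjugate methylation and aldol addition. Dieckmann closure and dehydration then build the six-membered dienone ring, the dihydrofuran ring closes last, and the phenol is methylated.
- Enabling feature: the aryl group on C2 is 3,4,5-trimethoxyphenyl, so its 4-oxygen (para to C2) can be a free phenol and C2 a benzylic CH2 that is oxidised to a p-quinone methide. O1 is the enol oxygen on C7a of the cyclohexadienone ring (a vinylogous acid with C6=O) and can reach C2 through a five-membered transition state.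
- Stereochemistry: C3 comes from ligand-controlled copper-catalysed methyl addition, C5 from esterase desymmetrisation of the allyl(methoxy)malonate, and C2 is set trans to C3 in the ring closure under thermodynamic control.

Key step: step 10

Assumption: pig liver esterase is taken to cleave the pro-S ester group of 7 (giving (R)-8), and the (R,SFc)-Josiphos ligand is taken to deliver methyl to the Re face of C4 of enone 4; the sense of both would be confirmed on a first batch and the mirror-image ligand used if needed.

Step 1
Reactants: 1 4-allyl-2,6-dimethoxyphenol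
Product: 2 (4-allyl-2,6-dimethoxyphenoxy)triisopropylsilane
Conditions: TIPSCl (1.3 equiv), imidazole (2.5 equiv), DMF, 40 °C
Reagents that add atoms: chlorotriisopropylsilane, CC(C)[Si](Cl)(C(C)C)C(C)C
Why: Silyl ether formation on the phenol; the bulky triisopropylsilyl group should keep the acidic OH out of the Grignard, amide-base and acid steps that follow and is removable with fluoride without touching the allyl group.

Step 2
Reactants: 2 (4-allyl-2,6-dimethoxyphenoxy)triisopropylsilane; 3 but-3-en-2-one
Product: 4 (3E)-5-{3,5-dimethoxy-4-[(triisopropylsilyl)oxy]phenyl}pent-3-en-2-one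
Conditions: 3 (3 equiv), second-generation Hoveyda–Grubbs catalyst RuCl2(H2IMes)(=CH-C6H4-2-OiPr) (3 mol %), CH2Cl2, 40 °C
Reagents that add atoms: none
Why: Olefin cross-metathesis of a terminal allylarene with an electron-poor vinyl ketone should favour the cross product over homodimers and give the E enone, with loss of ethene as the driving force.

Step 3
Reactants: 5 dimethyl 2-methoxypropanedioate; 6 allyl bromide
Product: 7 dimethyl 2-allyl-2-methoxypropanedioate
Conditions: NaH (1.1 equiv), THF, 0 °C; then 6 (1.2 equiv), 0 °C → rt
Reagents that add atoms: none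
Why: Malonate alkylation, in which the sodium enolate of the 2-methoxymalonate is C-allylated by SN2 displacement of bromide, creates the fully substituted carbon as a prochiral centre with two enantiotopic ester groups.

Step 4
Reactants: 7 dimethyl 2-allyl-2-methoxypropanedioate
Product: 8 (2R)-2-methoxy-2-(methoxycarbonyl)pent-4-enoic acid
Conditions: pig liver esterase, 0.1 M phosphate buffer pH 7.5, DMSO (10 vol %), 25 °C, pH-stat with 1 M NaOH (1.0 equiv); then 1 M HCl to pH 2
Reagents that add atoms: water, O
Why: Enzymatic desymmetrisation by enantiotopic-group-selective ester hydrolysis, a reaction type established for 2,2-disubstituted dimethyl malonates, should stop at the half-ester because the carboxylate is not a substrate, and the enzyme fixes the quaternary centre (the later C5) as R by choosing one of the two ester groups.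

Step 5
Reactants: 8 (2R)-2-methoxy-2-(methoxycarbonyl)pent-4-enoic acid
Product: 10 methyl (2R)-2-(hydroxymethyl)-2-methoxypent-4-enoate, via isobutyl carbonic mixed anhydride 9 (not isolated)
Conditions: iBuOCOCl (1.1 equiv), N-methylmorpholine (1.1 equiv), THF, −15 °C; then NaBH4 (2 equiv), H2O, −15 → 0 °C
Reagents that add atoms: none
Why: Mixed-anhydride activation followed by borohydride reduction should reduce the carboxyl group alone, leaving the methyl ester, the alkene and the quaternary centre untouched (borane would hydroborate the allyl group).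

Step 6
Reactants: 10 methyl (2R)-2-(hydroxymethyl)-2-methoxypent-4-enoate
Product: 11 methyl (2R)-2-formyl-2-methoxypent-4-enoate
Conditions: Dess–Martin periodinane (1.3 equiv), CH2Cl2, 0 °C → rt
Reagents that add atoms: none
Why: Dess–Martin oxidation of the neopentylic primary alcohol should give the aldehyde under neutral conditions, and the absence of an α-hydrogen rules out enolisation or epimerisation.

Step 7
Reactants: 4 (3E)-5-{3,5-dimethoxy-4-[(triisopropylsilyl)oxy]phenyl}pent-3-en-2-one; 11 methyl (2R)-2-formyl-2-methoxypent-4-enoate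
Product: 13 methyl (2R,5R)-4-acetyl-6-{3,5-dimethoxy-4-[(triisopropylsilyl)oxy]phenyl}-3-hydroxy-2-methoxy-5-methyl-2-(prop-2-en-1-yl)hexanoate (mixture at C3 and C4), via bromomagnesium enolate 12 (not isolated)
Conditions: 4 (1.3 equiv), CuBr·SMe2 (5 mol %), (R)-1-[(SFc)-2-(diphenylphosphino)ferrocenyl]ethyldicyclohexylphosphine (Josiphos, 6 mol %), MeMgBr (1.3 equiv), tBuOMe, −75 °C; then 11 (1.0 equiv), −75 °C; aq NH4Cl
Reagents that add atoms: methylmagnesium bromide, C[Mg]Br
Why: Copper-catalysed asymmetric conjugate addition of the Grignard reagent, in which the chiral ferrocenyl diphosphine directs methyl to the Re face of C4 of the enone and so sets the later C3 centre (R at this stage), gives the magnesium enolate regiospecifically at the internal carbon, and this enolate is intercepted by the non-enolisable, chelating α-methoxy aldehyde in an aldol addition that forms the later C3a–C4 bond; the two additional centres arise as a mixture and are removed in step 8.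

Step 8
Reactants: 13 methyl (2R,5R)-4-acetyl-6-{3,5-dimethoxy-4-[(triisopropylsilyl)oxy]phenyl}-3-hydroxy-2-methoxy-5-methyl-2-(prop-2-en-1-yl)hexanoate
Product: 15 (6R)-6-allyl-4-[(2R)-1-{3,5-dimethoxy-4-[(triisopropylsilyl)oxy]phenyl}propan-2-yl]-3-hydroxy-6-methoxycyclohexa-2,4-dien-1-one, via ring-closed ketol 14 (not isolated)
Conditions: LiN(SiMe3)2 (3.3 equiv), THF, −78 → −20 °C; 1 M HCl; crude in CH2Cl2, TsOH·H2O (10 mol %), rt
Reagents that add atoms: none
Why: Dieckmann-type (intramolecular Claisen) condensation of the kinetically formed methyl-ketone enolate onto the methyl ester should close the six-membered 1,3-dione (a δ-keto ester cyclisation; enolisation also shuts off retro-aldol cleavage, and the other enolate could only give a four-membered ring), after which acid-catalysed dehydration of the β-hydroxy ketone gives the conjugated vinylogous acid and erases both aldol centres without touching the quaternary or the methyl-bearing centre.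

Step 9
Reactants: 15 (6R)-6-allyl-4-[(2R)-1-{3,5-dimethoxy-4-[(triisopropylsilyl)oxy]phenyl}propan-2-yl]-3-hydroxy-6-methoxycyclohexa-2,4-dien-1-one
Product: 16 (6R)-6-allyl-3-hydroxy-4-[(2R)-1-(4-hydroxy-3,5-dimethoxyphenyl)propan-2-yl]-6-methoxycyclohexa-2,4-dien-1-one
Conditions: Bu4NF (1.2 equiv), AcOH (1.2 equiv), THF, 0 °C
Reagents that add atoms: none
Why: Fluoride-induced cleavage of the aryl silyl ether, buffered with acetic acid so that neither the vinylogous acid nor the phenol sits as a naked anion, should unmask the para-phenol needed for the oxidation.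

Step 10
Reactants: 16 (6R)-6-allyl-3-hydroxy-4-[(2R)-1-(4-hydroxy-3,5-dimethoxyphenyl)propan-2-yl]-6-methoxycyclohexa-2,4-dien-1-one
Product: 18 (2S,3S,5R)-5-allyl-2-(4-hydroxy-3,5-dimethoxyphenyl)-5-methoxy-3-methyl-2,3-dihydro-1-benzofuran-6(5H)-one, via p-quinone methide 17 (not isolated)
Conditions: Ag2O (2.0 equiv), CH2Cl2 (0.01 M), 4 Å molecular sieves, rt, dark
Reagents that add atoms: none
Why: Ag2O removes two electrons and two protons from the 4-hydroxy-3,5-dimethoxybenzyl unit of 16 (the phenol O–H and one C2–H) to give p-quinone methide 17, and the enol oxygen on C7a, present as its silver salt, adds to the methide carbon in an intramolecular 1,6-conjugate (oxa-Michael) addition that forms O1–C2 and restores the aromatic phenol. The closest known reaction type is the oxidation of 4-alkyl-2,6-dimethoxyphenols to p-quinone methides with Ag2O and their capture by oxygen nucleophiles, as used for 2-aryl-2,3-dihydrobenzofuran neolignans. The dihydrofuran ring closes in the 5-exo-trig mode, the oxygen attacking the exocyclic methide carbon. C2 is the only new stereocentre and is controlled by the existing C3 centre: the quinoid ring avoids the C3 methyl group in the closing transition state, and because the phenolate of 18 can reopen to 17 with loss of the vinylogous carboxylate, any cis isomer should drain to the more stable 2,3-trans (2S,3S) ring. Chemoselectivity in the oxidation is secured by the free para-phenol being the only group in 16 that Ag2O oxidises (the vinylogous acid only forms a salt and the allyl group is inert), and oxygen is preferred over carbon because attack by C7 would give a bridged bicycle with a bridgehead double bond. High dilution and stopping at full conversion should keep intermolecular capture, tautomerisation of the methide to a styrene and over-oxidation of the product phenol in check.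

Step 11
Reactants: 18 (2S,3S,5R)-5-allyl-2-(4-hydroxy-3,5-dimethoxyphenyl)-5-methoxy-3-methyl-2,3-dihydro-1-benzofuran-6(5H)-one
Product: 19 (2S,3S,5R)-5-allyl-5-methoxy-3-methyl-2-(3,4,5-trimethoxyphenyl)-2,3-dihydro-1-benzofuran-6(5H)-one
Conditions: MeI (3 equiv), K2CO3 (1.5 equiv), acetone, rt
Reagents that add atoms: iodomethane, CI
Why: Williamson O-methylation of the only remaining acidic hydroxyl group (the hindered 4-phenol) should give the trimethoxyphenyl ring, and capping the phenol also removes the quinone methide pathway by which C2 could still open.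

**Compound list**
1 | 4-allyl-2,6-dimethoxyphenol | C=CCc1cc(OC)c(O)c(OC)c1 | starting material
2 | (4-allyl-2,6-dimethoxyphenoxy)triisopropylsilane | C=CCc1cc(OC)c(O[Si](C(C)C)(C(C)C)C(C)C)c(OC)c1 | intermediate
3 | but-3-en-2-one (methyl vinyl ketone) | C=CC(C)=O | starting material
4 | (3E)-5-{3,5-dimethoxy-4-[(triisopropylsilyl)oxy]phenyl}pent-3-en-2-one | CC(=O)/C=C/Cc1cc(OC)c(O[Si](C(C)C)(C(C)C)C(C)C)c(OC)c1 | intermediate
5 | dimethyl 2-methoxypropanedioate (dimethyl methoxymalonate) | COC(C(=O)OC)C(=O)OC | starting material
6 | allyl bromide (3-bromoprop-1-ene) | C=CCBr | starting material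
7 | dimethyl 2-allyl-2-methoxypropanedioate | C=CCC(OC)(C(=O)OC)C(=O)OC | intermediate
8 | (2R)-2-methoxy-2-(methoxycarbonyl)pent-4-enoic acid | C=CC[C@@](C(=O)OC)(OC)C(=O)O | intermediate
9 | isobutyl carbonic mixed anhydride of 8 (descriptor 2S by priority change only, same spatial arrangement as 8) | C=CC[C@@](C(=O)OC)(OC)C(=O)OC(=O)OCC(C)C | intermediate
10 | methyl (2R)-2-(hydroxymethyl)-2-methoxypent-4-enoate | C=CC[C@@](C(=O)OC)(OC)CO | intermediate
11 | methyl (2R)-2-formyl-2-methoxypent-4-enoate | C=CC[C@@](C(=O)OC)(OC)C=O | intermediate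
12 | bromomagnesium (4R)-5-{3,5-dimethoxy-4-[(triisopropylsilyl)oxy]phenyl}-4-methylpent-2-en-2-olate (enolate geometry not defined) | CC(O[Mg]Br)=C[C@H](C)Cc1cc(OC)c(O[Si](C(C)C)(C(C)C)C(C)C)c(OC)c1 | intermediate
13 | methyl (2R,5R)-4-acetyl-6-{3,5-dimethoxy-4-[(triisopropylsilyl)oxy]phenyl}-3-hydroxy-2-methoxy-5-methyl-2-(prop-2-en-1-yl)hexanoate (mixture at C3 and C4) | C=CC[C@@](C(=O)OC)(OC)C(O)C(C(C)=O)[C@H](C)Cc1cc(OC)c(O[Si](C(C)C)(C(C)C)C(C)C)c(OC)c1 | intermediate
14 | (4R)-4-allyl-6-[(2R)-1-{3,5-dimethoxy-4-[(triisopropylsilyl)oxy]phenyl}propan-2-yl]-5-hydroxy-4-methoxycyclohexane-1,3-dione (mixture at C5 and C6) | C=CC[C@@]1(OC)C(O)C([C@H](C)Cc2cc(OC)c(O[Si](C(C)C)(C(C)C)C(C)C)c(OC)c2)C(=O)CC1=O | intermediate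
15 | (6R)-6-allyl-4-[(2R)-1-{3,5-dimethoxy-4-[(triisopropylsilyl)oxy]phenyl}propan-2-yl]-3-hydroxy-6-methoxycyclohexa-2,4-dien-1-one (one tautomer of the vinylogous acid drawn) | C=CC[C@@]1(OC)C=C([C@H](C)Cc2cc(OC)c(O[Si](C(C)C)(C(C)C)C(C)C)c(OC)c2)C(O)=CC1=O | intermediate
16 | (6R)-6-allyl-3-hydroxy-4-[(2R)-1-(4-hydroxy-3,5-dimethoxyphenyl)propan-2-yl]-6-methoxycyclohexa-2,4-dien-1-one | C=CC[C@@]1(OC)C=C([C@H](C)Cc2cc(OC)c(O)c(OC)c2)C(O)=CC1=O | intermediate
17 | (6R)-6-allyl-4-[(2R)-1-(3,5-dimethoxy-4-oxocyclohexa-2,5-dien-1-ylidene)propan-2-yl]-3-hydroxy-6-methoxycyclohexa-2,4-dien-1-one | C=CC[C@@]1(OC)C=C([C@H](C)C=C2C=C(OC)C(=O)C(OC)=C2)C(O)=CC1=O | intermediate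
18 | (2S,3S,5R)-5-allyl-2-(4-hydroxy-3,5-dimethoxyphenyl)-5-methoxy-3-methyl-2,3-dihydro-1-benzofuran-6(5H)-one | C=CC[C@@]1(OC)C=C2C(=CC1=O)O[C@H](c1cc(OC)c(O)c(OC)c1)[C@H]2C | intermediate
19 | (2S,3S,5R)-5-allyl-5-methoxy-3-methyl-2-(3,4,5-trimethoxyphenyl)-2,3-dihydro-1-benzofuran-6(5H)-one | C=CC[C@@]1(OC)C=C2C(=CC1=O)O[C@H](c1cc(OC)c(OC)c(OC)c1)[C@H]2C | target

**Step count**
Total: 11 steps. Longest linear sequence: 9 steps (steps 3 to 11, from 5 and 6 to 19); the aryl branch (steps 1 and 2) joins at step 7.

**Steps most likely to fail**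

Step 4. The esterase may discriminate poorly between the two enantiotopic ester groups of this allyl/methoxy-substituted malonate, or prefer the opposite one, so that 8 is obtained with low or reversed enantiomeric purity. The fallback sets out from 7 and replaces desymmetrisation by classical resolution. One equivalent of KOH in methanol should give racemic 2-methoxy-2-(methoxycarbonyl)pent-4-enoic acid F1. Fractional crystallisation with 1-phenylethylamine (the enantiomer that crystallises with the (R)-acid) from ethyl acetate/hexane should then deliver the less soluble salt, 1-phenylethylammonium (2R)-2-methoxy-2-(methoxycarbonyl)pent-4-enoate F2; the choice of amine enantiomer is fixed in a first screen. Acidification and extraction bring the material back to the route at 8.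

Step 8. The lithium aldolate may fragment by retro-aldol cleavage before the methyl ketone is enolised, or the ring-closed ketol may lose water sluggishly at room temperature. The fallback sets out from 13 and masks the carbinol first. Et3SiOTf and 2,6-lutidine in CH2Cl2 at −78 °C should give methyl (2R,5R)-4-acetyl-6-{3,5-dimethoxy-4-[(triisopropylsilyl)oxy]phenyl}-2-methoxy-5-methyl-2-(prop-2-en-1-yl)-3-[(triethylsilyl)oxy]hexanoate F3, which can no longer undergo retro-aldol cleavage. LiN(SiMe3)2 in THF then closes the ring to (4R)-4-allyl-6-[(2R)-1-{3,5-dimethoxy-4-[(triisopropylsilyl)oxy]phenyl}propan-2-yl]-4-methoxy-5-[(triethylsilyl)oxy]cyclohexane-1,3-dione F4. Aqueous HCl in THF followed by TsOH·H2O in CH2Cl2 should remove the triethylsilyl group (the aryl triisopropylsilyl ether is expected to survive) and eliminate water, which returns the material to the route at 15.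

Step 7. The magnesium enolate may be captured incompletely by the hindered aldehyde, lose its regiochemical integrity by proton transfer, or residual Grignard reagent may add to 11; deprotonation of the doubly activated C5 methylene of 4 is a further drain. The fallback sets out from 4 and separates the two bond formations. The same copper-catalysed methyl addition is quenched with Me3SiCl and Et3N to give the isolable silyl enol ether trimethyl{[(4R)-5-{3,5-dimethoxy-4-[(triisopropylsilyl)oxy]phenyl}-4-methylpent-2-en-2-yl]oxy}silane F5. A Mukaiyama aldol addition of F5 to 11 (one equivalent each, BF3·OEt2, CH2Cl2, −78 °C) should then give, after aqueous work-up, the aldol at which the route is rejoined, 13.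

**Further compounds**
F1 | step 4 | racemic 2-methoxy-2-(methoxycarbonyl)pent-4-enoic acid | C=CCC(OC)(C(=O)OC)C(=O)O
F2 | step 4 | 1-phenylethylammonium (2R)-2-methoxy-2-(methoxycarbonyl)pent-4-enoate (hand of the amine not drawn) | C=CC[C@@](C(=O)OC)(OC)C(=O)[O-].CC([NH3+])c1ccccc1
F3 | step 8 | methyl (2R,5R)-4-acetyl-6-{3,5-dimethoxy-4-[(triisopropylsilyl)oxy]phenyl}-2-methoxy-5-methyl-2-(prop-2-en-1-yl)-3-[(triethylsilyl)oxy]hexanoate | C=CC[C@@](C(=O)OC)(OC)C(O[Si](CC)(CC)CC)C(C(C)=O)[C@H](C)Cc1cc(OC)c(O[Si](C(C)C)(C(C)C)C(C)C)c(OC)c1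
F4 | step 8 | (4R)-4-allyl-6-[(2R)-1-{3,5-dimethoxy-4-[(triisopropylsilyl)oxy]phenyl}propan-2-yl]-4-methoxy-5-[(triethylsilyl)oxy]cyclohexane-1,3-dione | C=CC[C@@]1(OC)C(O[Si](CC)(CC)CC)C([C@H](C)Cc2cc(OC)c(O[Si](C(C)C)(C(C)C)C(C)C)c(OC)c2)C(=O)CC1=O
F5 | step 7 | trimethyl{[(4R)-5-{3,5-dimethoxy-4-[(triisopropylsilyl)oxy]phenyl}-4-methylpent-2-en-2-yl]oxy}silane | CC(O[Si](C)(C)C)=C[C@H](C)Cc1cc(OC)c(O[Si](C(C)C)(C(C)C)C(C)C)c(OC)c1
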